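**Retrosynthetic overview**

- The strategy rests on ring A (C1–C6, carotenoid numbering). Its only stereocentre, the C3 carbinol, is remote from the tetrasubstituted C5=C6 double bond, which is conjugated with the C7≡C8 alkyne. The C3–C4 bond joins that carbinol carbon to a CH2 that can be the terminus of an isopropenyl group.
- C3–C4 is therefore cut as a catalytic enantioselective Prins/carbonyl-ene closure of a racemic acyclic enynal. C6 becomes sp2 in this step, so both enantiomers of the precursor converge and the catalyst alone sets C3.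
- The enynal is traced back to an Ireland–Claisen rearrangement of an enynyl isobutyrate (C1–C6 bond, quaternary C1, isopropenyl group) and a one-carbon Wittig homologation that brings in C3.
- Chain: C8–C9 by Sonogashira coupling and C11=C12 by Wittig reaction with a C25 polyenal. The polyenal comes from (R)-alpha-ionone (source of C6') and the symmetrical C10 dialdehyde (C11'=C12' Wittig).
- Ring order: ring E is bought with (R)-alpha-ionone; ring A is the only ring formed, in step 9.

Key step: step 9

Assumption: the sense of induction of the confined chiral acid cannot be predicted with certainty, so the catalyst enantiomer that delivers the (R)-carbinol is used; the alkene geometry of the enynyl intermediates before the rearrangement and of the enol ether is erased later and is uncritical.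

**Route**

Step 1
Reactants: 1 3-(trimethylsilyl)prop-2-ynal; 2 ethyl 2-(triphenylphosphoranylidene)propanoate
Product: 3 ethyl (E)-2-methyl-5-(trimethylsilyl)pent-2-en-4-ynoate
Conditions: CH2Cl2, 0 °C → rt
Reagents that add atoms: none
Why: Wittig olefination of a reactive ynal by a stabilised alpha-methyl ylide should give the (E)-enynoate with good selectivity.

Step 2
Reactants: 3 ethyl (E)-2-methyl-5-(trimethylsilyl)pent-2-en-4-ynoate
Product: 4 (E)-2-methyl-5-(trimethylsilyl)pent-2-en-4-yn-1-ol
Conditions: i-Bu2AlH (2.2 equiv), CH2Cl2, −78 → 0 °C; Rochelle salt work-up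
Reagents that add atoms: none
Why: Ester reduction by 1,2-hydride delivery should give the allylic alcohol, and the silylalkyne is not hydroaluminated at low temperature.

Step 3
Reactants: 4 (E)-2-methyl-5-(trimethylsilyl)pent-2-en-4-yn-1-ol; 5 2-methylpropanoyl chloride
Product: 6 (E)-2-methyl-5-(trimethylsilyl)pent-2-en-4-yn-1-yl 2-methylpropanoate
Conditions: pyridine, DMAP (cat.), CH2Cl2, 0 °C → rt
Reagents that add atoms: none
Why: DMAP-catalysed acylation of the primary allylic alcohol installs the isobutyrate that carries C1 and its two methyl groups.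

Step 4
Reactants: 6 (E)-2-methyl-5-(trimethylsilyl)pent-2-en-4-yn-1-yl 2-methylpropanoate
Product: 9 racemic 2,2,4-trimethyl-3-[(trimethylsilyl)ethynyl]pent-4-enoic acid, via silyl ketene acetal 7 (not isolated), via trimethylsilyl ester 8 (not isolated)
Conditions: LiN(i-Pr)2, THF, −78 °C; Me3SiCl/Et3N, −78 → 65 °C; aq. HCl work-up
Reagents that add atoms: none
Why: Ireland–Claisen rearrangement: the O-silyl ketene acetal of the isobutyrate has no enolate geometry issue, and its chair [3,3] shift joins the fully substituted ketene-acetal carbon (C1) to the alkyne-bearing allyl terminus (C6), creating the quaternary centre, the racemic C6 methine (erased in step 9) and the isopropenyl group in one event.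

Step 5
Reactants: 9 racemic 2,2,4-trimethyl-3-[(trimethylsilyl)ethynyl]pent-4-enoic acid
Product: 10 racemic 2,2,4-trimethyl-3-[(trimethylsilyl)ethynyl]pent-4-en-1-ol
Conditions: LiAlH4, Et2O, 0 °C → reflux; Rochelle salt work-up
Reagents that add atoms: none
Why: LiAlH4 reduction of the hindered carboxylic acid should give the neopentyl alcohol, while the isolated silylalkyne and the 1,1-disubstituted alkene are inert to hydride.

Step 6
Reactants: 10 racemic 2,2,4-trimethyl-3-[(trimethylsilyl)ethynyl]pent-4-en-1-ol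
Product: 11 racemic 2,2,4-trimethyl-3-[(trimethylsilyl)ethynyl]pent-4-enal
Conditions: Dess–Martin periodinane, CH2Cl2, 0 °C → rt
Reagents that add atoms: none
Why: Dess–Martin oxidation of the primary alcohol stops at the aldehyde, which has no alpha-hydrogen and cannot enolise.

Step 7
Reactants: 11 racemic 2,2,4-trimethyl-3-[(trimethylsilyl)ethynyl]pent-4-enal
Product: 12 racemic 1-methoxy-3,3,5-trimethyl-4-[(trimethylsilyl)ethynyl]hexa-1,5-diene (E/Z mixture)
Conditions: MeOCH2PPh3Cl, KN(SiMe3)2, THF, 0 °C; then 11, 0 °C → rt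
Reagents that add atoms: (methoxymethyl)triphenylphosphonium chloride, COC[P+](c1ccccc1)(c1ccccc1)c1ccccc1.[Cl-]
Why: Wittig one-carbon homologation: the non-stabilised methoxymethylidene ylide adds even to the neopentyl, non-enolisable aldehyde and gives the enol ether that carries C3.

Step 8
Reactants: 12 racemic 1-methoxy-3,3,5-trimethyl-4-[(trimethylsilyl)ethynyl]hexa-1,5-diene
Product: 13 racemic 3,3,5-trimethyl-4-[(trimethylsilyl)ethynyl]hex-5-enal
Conditions: 1 M aq. HCl, THF, 0 °C → rt, stopped at full conversion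
Reagents that add atoms: water, O
Why: Acid-catalysed enol ether hydrolysis (C-protonation, hydration of the oxocarbenium ion, loss of methanol) unveils the aldehyde, and dilute aqueous acid at low temperature lets water outcompete the pendant alkene for the oxocarbenium ion.

Step 9
Reactants: 13 racemic 3,3,5-trimethyl-4-[(trimethylsilyl)ethynyl]hex-5-enal
Product: 14 (R)-3,5,5-trimethyl-4-[(trimethylsilyl)ethynyl]cyclohex-3-en-1-ol
Conditions: confined chiral imidodiphosphorimidate Brønsted acid (5 mol %), CHCl3/cyclohexane, 5 Å molecular sieves, −20 °C → rt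
Reagents that add atoms: none
Why: Proposed new method: the confined chiral acid activates the aldehyde of 13, the nucleophilic CH2 terminus (C4) of the isopropenyl group attacks C3 through a chair-like transition state helped by the gem-dimethyl group, and the tertiary C5 cation held in the chiral ion pair gives up the propargylic C6 proton to the counteranion, which regenerates the acid and leaves the conjugated tetrasubstituted C5=C6 enyne. The closest known reaction types are the Lewis-acid-promoted type 2 intramolecular carbonyl-ene (Prins) cyclization of 5-methylhex-5-enals to cyclohexanols and chiral-acid-catalysed asymmetric carbonyl-ene cyclizations of olefinic aldehydes. Ring A closes by formation of C3–C4 in the 6-endo-trig mode with respect to the alkene. The C3 stereocentre is controlled by the catalyst pocket alone, which selects one aldehyde face, and because C6 becomes sp2 both enantiomers of 13 should converge on (R)-14. The step needs facial selectivity that overrides the racemic C6 centre and proton loss toward C6 instead of the C5 methyl group or C4; the propargylic acidity of C6–H and the conjugation gained favour this, and reversible protonation by the acid should funnel any non-conjugated alkene isomer to the enyne.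

Step 10
Reactants: 14 (R)-3,5,5-trimethyl-4-[(trimethylsilyl)ethynyl]cyclohex-3-en-1-ol
Product: 15 (R)-4-ethynyl-3,5,5-trimethylcyclohex-3-en-1-ol
Conditions: K2CO3 (0.2 equiv), MeOH, rt
Reagents that add atoms: none
Why: Methoxide-catalysed protodesilylation cleaves the alkynyl C–Si bond and leaves the carbinol stereocentre untouched.

Step 11
Reactants: 16 but-2-yn-1-ol
Product: 18 (E)-3-iodobut-2-en-1-ol, via alkenylzirconocene 17 (not isolated)
Conditions: Cp2Zr(H)Cl (2.2 equiv), THF, 0 °C → rt; then I2, −78 → 0 °C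
Reagents that add atoms: iodine, II
Why: Hydrozirconation–iodinolysis: syn addition of Zr–H places zirconium on the less hindered, methyl-bearing alkyne carbon after equilibration, and iodine cleaves the C–Zr bond with retention to give the (E)-iodide.

Step 12
Reactants: 15 (R)-4-ethynyl-3,5,5-trimethylcyclohex-3-en-1-ol; 18 (E)-3-iodobut-2-en-1-ol
Product: 19 (R)-4-[(E)-5-hydroxy-3-methylpent-3-en-1-yn-1-yl]-3,5,5-trimethylcyclohex-3-en-1-ol
Conditions: PdCl2(PPh3)2 (2 mol %), CuI (4 mol %), i-Pr2NH, THF, rt, degassed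
Reagents that add atoms: none
Why: Sonogashira coupling forms C8–C9 with retention of the vinyl iodide geometry and tolerates both free hydroxyl groups, so the 9E enyne should result.

Step 13
Reactants: 19 (R)-4-[(E)-5-hydroxy-3-methylpent-3-en-1-yn-1-yl]-3,5,5-trimethylcyclohex-3-en-1-ol
Product: 20 {(2E)-5-[(4R)-4-hydroxy-2,6,6-trimethylcyclohex-1-en-1-yl]-3-methylpent-2-en-4-yn-1-yl}triphenylphosphonium bromide
Conditions: Ph3P·HBr, MeOH, rt
Reagents that add atoms: triphenylphosphine hydrobromide, [Br-].[PH+](c1ccccc1)(c1ccccc1)c1ccccc1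
Why: Acid-mediated allylic substitution (phosphonium salt formation): only the primary allylic, enyne-conjugated alcohol ionises and triphenylphosphine captures it at the unhindered terminus, while the secondary homoallylic ring alcohol does not react.

Step 14
Reactants: 21 (R)-alpha-ionone
Product: 22 (1E)-3-methyl-1-[(1R)-2,6,6-trimethylcyclohex-2-en-1-yl]penta-1,4-dien-3-ol (both C3 epimers)
Conditions: CH2=CHMgBr, THF, −20 → 0 °C; aq. NH4Cl work-up
Reagents that add atoms: vinylmagnesium bromide, C=C[Mg]Br
Why: Grignard 1,2-addition to the enone carbonyl gives the tertiary bis-allylic alcohol without touching C6', and the new carbinol centre is lost again in step 15.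

Step 15
Reactants: 22 (1E)-3-methyl-1-[(1R)-2,6,6-trimethylcyclohex-2-en-1-yl]penta-1,4-dien-3-ol
Product: 23 {(2E,4E)-3-methyl-5-[(1R)-2,6,6-trimethylcyclohex-2-en-1-yl]penta-2,4-dien-1-yl}triphenylphosphonium bromide
Conditions: Ph3P·HBr, MeOH, rt
Reagents that add atoms: triphenylphosphine hydrobromide, [Br-].[PH+](c1ccccc1)(c1ccccc1)c1ccccc1
Why: Phosphonium salt formation with allylic transposition: the tertiary alcohol ionises to a pentadienyl cation that triphenylphosphine captures at the primary terminus, mainly as the 9'E salt, under conditions mild enough to leave the ring double bond and C6' in place.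

Step 16
Reactants: 23 {(2E,4E)-3-methyl-5-[(1R)-2,6,6-trimethylcyclohex-2-en-1-yl]penta-2,4-dien-1-yl}triphenylphosphonium bromide; 24 (2E,4E,6E)-2,7-dimethylocta-2,4,6-trienedial (3 equiv)
Product: 26 (2E,4E,6E,8E,10E,12E)-2,7,11-trimethyl-13-[(1R)-2,6,6-trimethylcyclohex-2-en-1-yl]trideca-2,4,6,8,10,12-hexaenal, via phosphorus ylide 25 (not isolated)
Conditions: NaOMe, MeOH/CH2Cl2, 0 °C → rt; then heptane, 90 °C
Reagents that add atoms: none
Why: Wittig olefination of one formyl group of the symmetrical dialdehyde used in excess forms C11'=C12'; the first olefination deactivates the remaining aldehyde, and heating converts the hindered 11'Z isomer into the all-E aldehyde.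

Step 17
Reactants: 20 {(2E)-5-[(4R)-4-hydroxy-2,6,6-trimethylcyclohex-1-en-1-yl]-3-methylpent-2-en-4-yn-1-yl}triphenylphosphonium bromide; 26 (2E,4E,6E,8E,10E,12E)-2,7,11-trimethyl-13-[(1R)-2,6,6-trimethylcyclohex-2-en-1-yl]trideca-2,4,6,8,10,12-hexaenal
Product: 28 (3R,6'R)-7,8-didehydro-beta,epsilon-caroten-3-ol (target), via phosphorus ylide 27 (not isolated)
Conditions: NaOMe, MeOH/CH2Cl2, rt, dark, argon; then heptane/EtOH, 80 °C; crystallisation
Reagents that add atoms: none
Why: Wittig olefination forms C11=C12; the hindered 11Z isomer should isomerise thermally to the all-E polyene, and methoxide at room temperature affects neither the C3 carbinol nor the C6' methine.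

**Compound list**

1 | 3-(trimethylsilyl)prop-2-ynal | C[Si](C)(C)C#CC=O | starting material
2 | ethyl 2-(triphenylphosphoranylidene)propanoate | CCOC(=O)C(C)=P(c1ccccc1)(c1ccccc1)c1ccccc1 | starting material
3 | ethyl (E)-2-methyl-5-(trimethylsilyl)pent-2-en-4-ynoate | CCOC(=O)/C(C)=C/C#C[Si](C)(C)C | intermediate
4 | (E)-2-methyl-5-(trimethylsilyl)pent-2-en-4-yn-1-ol | OC/C(C)=C/C#C[Si](C)(C)C | intermediate
5 | 2-methylpropanoyl chloride | CC(C)C(Cl)=O | starting material
6 | (E)-2-methyl-5-(trimethylsilyl)pent-2-en-4-yn-1-yl 2-methylpropanoate | CC(C)C(=O)OC/C(C)=C/C#C[Si](C)(C)C | intermediate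
7 | trimethyl{[2-methyl-1-{[(E)-2-methyl-5-(trimethylsilyl)pent-2-en-4-yn-1-yl]oxy}prop-1-en-1-yl]oxy}silane (silyl ketene acetal) | CC(C)=C(O[Si](C)(C)C)OC/C(C)=C/C#C[Si](C)(C)C | intermediate
8 | trimethylsilyl 2,2,4-trimethyl-3-[(trimethylsilyl)ethynyl]pent-4-enoate (racemic) | C[Si](C)(C)OC(=O)C(C)(C)C(C#C[Si](C)(C)C)C(C)=C | intermediate
9 | 2,2,4-trimethyl-3-[(trimethylsilyl)ethynyl]pent-4-enoic acid (racemic) | OC(=O)C(C)(C)C(C#C[Si](C)(C)C)C(C)=C | intermediate
10 | 2,2,4-trimethyl-3-[(trimethylsilyl)ethynyl]pent-4-en-1-ol (racemic) | OCC(C)(C)C(C#C[Si](C)(C)C)C(C)=C | intermediate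
11 | 2,2,4-trimethyl-3-[(trimethylsilyl)ethynyl]pent-4-enal (racemic) | O=CC(C)(C)C(C#C[Si](C)(C)C)C(C)=C | intermediate
12 | 1-methoxy-3,3,5-trimethyl-4-[(trimethylsilyl)ethynyl]hexa-1,5-diene (racemic, E/Z mixture) | COC=CC(C)(C)C(C#C[Si](C)(C)C)C(C)=C | intermediate
13 | 3,3,5-trimethyl-4-[(trimethylsilyl)ethynyl]hex-5-enal (racemic) | O=CCC(C)(C)C(C#C[Si](C)(C)C)C(C)=C | intermediate
14 | (R)-3,5,5-trimethyl-4-[(trimethylsilyl)ethynyl]cyclohex-3-en-1-ol | CC1=C(C#C[Si](C)(C)C)C(C)(C)C[C@H](O)C1 | intermediate
15 | (R)-4-ethynyl-3,5,5-trimethylcyclohex-3-en-1-ol | CC1=C(C#C)C(C)(C)C[C@H](O)C1 | intermediate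
16 | but-2-yn-1-ol | CC#CCO | starting material
17 | O,C-bis(chlorozirconocene) adduct of (E)-but-2-en-1-ol (zirconium on C3 and on oxygen) | C/C(=C\CO[Zr](Cl)(C1C=CC=C1)C1C=CC=C1)[Zr](Cl)(C1C=CC=C1)C1C=CC=C1 | intermediate
18 | (E)-3-iodobut-2-en-1-ol | C/C(I)=C\CO | intermediate
19 | (R)-4-[(E)-5-hydroxy-3-methylpent-3-en-1-yn-1-yl]-3,5,5-trimethylcyclohex-3-en-1-ol | CC1=C(C#C/C(C)=C/CO)C(C)(C)C[C@H](O)C1 | intermediate
20 | {(2E)-5-[(4R)-4-hydroxy-2,6,6-trimethylcyclohex-1-en-1-yl]-3-methylpent-2-en-4-yn-1-yl}triphenylphosphonium bromide | CC1=C(C#C/C(C)=C/C[P+](c2ccccc2)(c2ccccc2)c2ccccc2)C(C)(C)C[C@H](O)C1.[Br-] | intermediate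
21 | (R)-alpha-ionone | CC1=CCCC(C)(C)[C@H]1/C=C/C(C)=O | starting material
22 | (1E)-3-methyl-1-[(1R)-2,6,6-trimethylcyclohex-2-en-1-yl]penta-1,4-dien-3-ol (both C3 epimers) | CC1=CCCC(C)(C)[C@H]1/C=C/C(C)(O)C=C | intermediate
23 | {(2E,4E)-3-methyl-5-[(1R)-2,6,6-trimethylcyclohex-2-en-1-yl]penta-2,4-dien-1-yl}triphenylphosphonium bromide | CC1=CCCC(C)(C)[C@H]1/C=C/C(C)=C/C[P+](c2ccccc2)(c2ccccc2)c2ccccc2.[Br-] | intermediate
24 | (2E,4E,6E)-2,7-dimethylocta-2,4,6-trienedial | O=C/C(C)=C/C=C/C=C(C)/C=O | starting material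
25 | {(2E,4E)-3-methyl-5-[(1R)-2,6,6-trimethylcyclohex-2-en-1-yl]penta-2,4-dien-1-ylidene}triphenylphosphorane | CC1=CCCC(C)(C)[C@H]1/C=C/C(C)=C/C=P(c2ccccc2)(c2ccccc2)c2ccccc2 | intermediate
26 | (2E,4E,6E,8E,10E,12E)-2,7,11-trimethyl-13-[(1R)-2,6,6-trimethylcyclohex-2-en-1-yl]trideca-2,4,6,8,10,12-hexaenal | CC1=CCCC(C)(C)[C@H]1/C=C/C(C)=C/C=C/C(C)=C/C=C/C=C(C)/C=O | intermediate
27 | {(2E)-5-[(4R)-4-hydroxy-2,6,6-trimethylcyclohex-1-en-1-yl]-3-methylpent-2-en-4-yn-1-ylidene}triphenylphosphorane | CC1=C(C#C/C(C)=C/C=P(c2ccccc2)(c2ccccc2)c2ccccc2)C(C)(C)C[C@H](O)C1 | intermediate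
28 | (3R,6'R)-7,8-didehydro-beta,epsilon-caroten-3-ol | CC1=CCCC(C)(C)[C@H]1/C=C/C(C)=C/C=C/C(C)=C/C=C/C=C(C)/C=C/C=C(\C)C#CC1=C(C)C[C@@H](O)CC1(C)C | target

**Step count and risks**

Total step count: 17. Longest linear sequence: 13 steps (steps 1 to 10, 12, 13 and 17).

The three steps most likely to fail:

1. Step 9 (the new method). The catalyst may fail to override the racemic C6 centre, so that one enantiomer of the substrate cyclises with poor facial selectivity. Proton loss may also stop at a non-conjugated alkene isomer. The fallback uses known chemistry, sets out from 13 and comes back to the route at 15.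
   - Closure of 13 with Me2AlCl in CH2Cl2 at −78 °C is a Lewis-acid type 2 carbonyl-ene reaction with hydrogen transfer from the methyl group. It should give racemic 5,5-dimethyl-3-methylidene-4-[(trimethylsilyl)ethynyl]cyclohexan-1-ol F1.
   - Catalytic p-toluenesulfonic acid in benzene should move the exocyclic double bond into conjugation with the alkyne. This gives racemic 3,5,5-trimethyl-4-[(trimethylsilyl)ethynyl]cyclohex-3-en-1-ol F2.
   - Lipase-catalysed acylation (Pseudomonas cepacia lipase, vinyl acetate, t-BuOMe) follows. By the empirical size rule for secondary alcohols it should acylate the (R)-enantiomer. It would give (R)-3,5,5-trimethyl-4-[(trimethylsilyl)ethynyl]cyclohex-3-en-1-yl acetate F3 beside unreacted (S)-3,5,5-trimethyl-4-[(trimethylsilyl)ethynyl]cyclohex-3-en-1-ol F4, separable by chromatography.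
   - K2CO3 in MeOH then removes the acetyl and the silyl group of F3 together and gives 15. F4 can be turned into F3 by Mitsunobu inversion with acetic acid.

2. Step 8. During the acidic hydrolysis the oxocarbenium ion or the freed aldehyde may be trapped by the isopropenyl group, which is an uncatalysed racemic ring closure before the chiral acid is present. The fallback is an Arndt–Eistert homologation under non-acidic conditions; it sets out from 9 and comes back at 13.
   - Oxalyl chloride with catalytic DMF should give 2,2,4-trimethyl-3-[(trimethylsilyl)ethynyl]pent-4-enoyl chloride F5.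
   - Excess diazomethane in Et2O should give 1-diazo-3,3,5-trimethyl-4-[(trimethylsilyl)ethynyl]hex-5-en-2-one F6.
   - Photochemical Wolff rearrangement in MeOH should give methyl 3,3,5-trimethyl-4-[(trimethylsilyl)ethynyl]hex-5-enoate F7.
   - i-Bu2AlH in CH2Cl2 at −78 °C should then give 13.

3. Step 17. The Wittig reaction may give incomplete E selectivity at C11=C12, and the thermal isomerisation that corrects it may scramble the C9=C10 geometry next to the alkyne or degrade the polyene. The fallback replaces the phosphonium salt by a phosphonate; it sets out from 18, uses 15 and 26, and comes back at 28.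
   - PBr3 in Et2O at 0 °C should convert 18 into (E)-1-bromo-3-iodobut-2-ene F8.
   - Michaelis–Arbuzov reaction with P(OEt)3 should give diethyl [(E)-3-iodobut-2-en-1-yl]phosphonate F9.
   - Sonogashira coupling of F9 with 15 (PdCl2(PPh3)2, CuI, i-Pr2NH) should give diethyl {(2E)-5-[(4R)-4-hydroxy-2,6,6-trimethylcyclohex-1-en-1-yl]-3-methylpent-2-en-4-yn-1-yl}phosphonate F10.
   - Horner–Wadsworth–Emmons olefination of 26 with F10 (NaN(SiMe3)2, 2 equiv, THF, −78 → 0 °C) should give 28 with high E selectivity and without a heating step.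

Further compounds
F1 | step 9 | 5,5-dimethyl-3-methylidene-4-[(trimethylsilyl)ethynyl]cyclohexan-1-ol (racemic, diastereomer mixture) | C=C1CC(O)CC(C)(C)C1C#C[Si](C)(C)C
F2 | step 9 | 3,5,5-trimethyl-4-[(trimethylsilyl)ethynyl]cyclohex-3-en-1-ol (racemic) | CC1=C(C#C[Si](C)(C)C)C(C)(C)CC(O)C1
F3 | step 9 | (R)-3,5,5-trimethyl-4-[(trimethylsilyl)ethynyl]cyclohex-3-en-1-yl acetate | CC1=C(C#C[Si](C)(C)C)C(C)(C)C[C@H](OC(C)=O)C1
F4 | step 9 | (S)-3,5,5-trimethyl-4-[(trimethylsilyl)ethynyl]cyclohex-3-en-1-ol | CC1=C(C#C[Si](C)(C)C)C(C)(C)C[C@@H](O)C1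
F5 | step 8 | 2,2,4-trimethyl-3-[(trimethylsilyl)ethynyl]pent-4-enoyl chloride (racemic) | C=C(C)C(C#C[Si](C)(C)C)C(C)(C)C(Cl)=O
F6 | step 8 | 1-diazo-3,3,5-trimethyl-4-[(trimethylsilyl)ethynyl]hex-5-en-2-one (racemic) | C=C(C)C(C#C[Si](C)(C)C)C(C)(C)C(=O)C=[N+]=[N-]
F7 | step 8 | methyl 3,3,5-trimethyl-4-[(trimethylsilyl)ethynyl]hex-5-enoate (racemic) | C=C(C)C(C#C[Si](C)(C)C)C(C)(C)CC(=O)OC
F8 | step 17 | (E)-1-bromo-3-iodobut-2-ene | C/C(I)=C\CBr
F9 | step 17 | diethyl [(E)-3-iodobut-2-en-1-yl]phosphonate | CCOP(=O)(C/C=C(\C)I)OCC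
F10 | step 17 | diethyl {(2E)-5-[(4R)-4-hydroxy-2,6,6-trimethylcyclohex-1-en-1-yl]-3-methylpent-2-en-4-yn-1-yl}phosphonate | CCOP(=O)(C/C=C(C)/C#CC1=C(C)C[C@@H](O)CC1(C)C)OCC
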